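## The problem

Target 11 is a C20 gibberellin whose ent-gibberellane core joins ring A (six-membered), ring B (five), ring C (six) and ring D (five), rings C and D forming a bicyclo[3.2.1]octane, and which carries a fifth ring, the δ-lactone that ties the C20 carboxyl on C10 to an oxygen on C12. There are ten stereocentres (C2, C3, C4, C5, C6, C8, C9, C10, C12, C13), three of them quaternary (C4, C8, C10) and crowded around ring B. Six of these (C4, C5, C8, C9, C10, C13) are those of the ent-kaurane diterpenoid acids and can be bought with the skeleton, but they cannot steer chemistry to the other four: C6 arises only when ring B is contracted, and C2, C3 and C12 are plain methylene carbons with no neighbouring functional group. The angular C20 methyl of the kauranes must also be raised to a carboxyl. The molecule tolerates little: the exocyclic C16=C17 alkene isomerises or hydrates in strong acid and reacts with electrophilic oxidants, the lactone opens in base, C6 can epimerise next to its carboxyl, and an ester at the axial C19 position is hard to cleave beside a lactone. The feature that invites a late ring closure lies in ring C, the chair of the bicyclooctane: the C15–C16 bridge takes the axial β positions at C8 and C13, so the axial positions at C9 and C12 both point to the α face. C9 carries C10 axially, the 12α hydrogen is axial, and the C20 carboxyl lies directly beneath it, so exchanging this one hydrogen for oxygen gives a hydroxy acid that can close only to the 20,12-lactone.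

## Retrosynthesis

**11 ⇒ 9.** The first cut is the C12–O bond of the lactone, together with the acyl C20–O bond that closes behind it. In the forward sense oxygen is inserted into the 12α C–H bond of triacid 9 and the resulting hydroxy acid 10 lactonises. Cutting only the acyl bond would leave 10, which is no simpler than 11 because the C12 stereocentre remains. Cutting C10–C20 or a ring B bond would spend the key step on framework that a kaurane already supplies. The chosen cut removes a ring and a stereocentre at once and lands on 9, the 12-deoxy 2β,3β-dihydroxy triacid, which is a known natural gibberellin of pumpkin seed. The forward reaction must pick one axial hydrogen, on the α face, out of many unactivated C–H bonds, beside an exocyclic alkene, three carboxylates and a diol. Only an enzyme pocket can do this, and cytochrome P450 monooxygenases are the catalyst class known to hydroxylate gibberellins at C12α.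

**9 ⇒ 7.** Next the C2–O and C3–O bonds are cut, giving triacid 7, itself a known gibberellin. Ring A of 7 offers no handle for building the cis-2β,3β-diol chemically; any osmylation or epoxidation would take the exocyclic alkene first, and three acids would need protection. The 2-oxoglutarate-dependent dioxygenases of gibberellin metabolism hydroxylate exactly these positions on the free acids. Two stereocentres disappear. The forward reaction must hydroxylate C3 and then C2, each on the β face, through mono-ol 8, with 2-oxoglutaric acid as the sacrificial co-substrate.

**7 ⇒ 4.** The C20 carboxyl is taken back to the angular methyl of diacid 4, the first gibberellin of the biosynthetic pathway. No chemical reagent oxidises this neopentyl methyl selectively, but a gibberellin 20-oxidase does so stepwise through alcohol 5 and aldehyde 6. No stereochemistry is involved. What is asked is that the enzyme carries on to the acid and does not expel C20 as CO2 at the aldehyde stage, which points to the 20-oxidase type of pumpkin seed.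

**4 ⇒ 1.** Finally ring B is re-expanded: the C6–C8 bond is cut, C7 is returned to the ring between C6 and C8, and its carboxyl becomes a methylene. This gives ent-kaurenoic acid 1, a purchasable diterpenoid acid that already holds C4, C5, C8, C9, C10 and C13 in the right configuration, the C19 carboxyl and the exocyclic alkene. Building the gibberellane skeleton from small fragments would cost tens of steps for what one known enzyme does. In the forward direction ent-kaurenoic acid oxidase hydroxylates C7 (2), contracts ring B with extrusion of C7 as the aldehyde (3) and oxidises the aldehyde to 4. The shift must create C6 with its carboxyl on the β face.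

## Roads not taken

Alternative 1: The cut is C6–C8, with ring C taken back to a phenol.
- Forward key step: phenol A1, a ring A block with an aryl group on quaternary C10 and a malonate at C6, would be oxidised with PhI(OAc)2. The malonate carbon attacks C8, para to the phenol oxygen, closing ring B and giving cyclohexa-2,5-dienone A2 with quaternary C8 and a propargyl group for ring D.
- Merits: it is purely chemical and of a well-known reaction class (oxidative dearomatisation with a stabilised carbon nucleophile). It makes the most congested quaternary centre and a ring in one step and leaves a carbonyl at C12, where the lactone oxygen is needed.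
- Weak points: A1 itself needs an enantioselective synthesis of ring A with four contiguous stereocentres (C2, C3, C4, C10), two of them quaternary. The configuration at C8 depends on which face of the arene the tether reaches, that is on the rotamer about the C9–C10 bond, and nothing in A1 secures it. After A2, ring D must still be closed from the alkyne to C13, one malonate ester removed with control of C6, the C12 ketone reduced to the axial 12α alcohol, and four methyl esters differentiated, including hydrolysis of the axial C19 ester beside the lactone. A realistic count is well above twenty steps.
- Comparison: this road is better in not depending on an enzyme for an unproven transformation, and it would give analogues. The chosen plan sets against it four steps, no protecting groups, all ten stereocentres either purchased or placed by enzymes, and a fallback in known biochemistry.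

Alternative 2: The cut is C10–C20.
- Forward key step: the 12α alcohol of a tetracyclic enone is carried as Se-phenyl selenocarbonate A3. (Me3Si)3SiH generates the alkoxycarbonyl radical, which adds 6-exo to C10, the β carbon of the C10=C1–C2(=O) enone, and gives lactone ketone A4 with C10 quaternary.
- Merits: the tether delivers C20 to the α face of C10 with no freedom, so the quaternary centre and the lactone form together with a predictable configuration. Cyclisation of alkoxycarbonyl radicals from selenocarbonates onto electron-poor alkenes is established, and the C2 ketone is a handle for the 2β-hydroxyl.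
- Weak points: A3 presupposes the 12α oxygen stereocentre, the B/C/D framework and a ring A enone with C3 and C4 set, so most of the problem is moved into its preparation. Radical attack at a fully substituted β carbon is slow, which gives time for loss of CO2 from the alkoxycarbonyl radical or for premature reduction. Silyl and acyl radicals can also add to the C16=C17 alkene. Afterwards the C2 ketone must be reduced to the equatorial 2β alcohol, the silyl ether removed, and the C7 and axial C19 methyl esters hydrolysed without opening the lactone.
- Comparison: the ring closure itself is on firmer ground than the enzymatic hydroxylation of the chosen plan, and its stereochemical outcome is guaranteed by geometry. The chosen plan sets against this that no C10–C20 bond has to be made at all (C20 is already in 1), that its precursor 9 is three steps from a purchasable compound, and that no deprotection follows.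

Alternative 3: The cut is C5–C6.
- Forward key step: with the lactone, ring A and the C/D bicycle in place, α-diazo ester A5 at C6 is decomposed with Rh2(O2CCPh3)4 (dirhodium tetrakis(triphenylacetate)). The carbenoid inserts into the equatorial C5–H bond of ring A, closes ring B and gives A6, the acetonide dimethyl ester of the target.
- Merits: intramolecular 1,5 C–H insertion is the standard way from diazo esters to cyclopentanes. It closes the last carbocycle late and sets C5 and C6 together. The lactone holds ring A close to the carbenoid, and the carbenoid carbon has no β hydrogen (C8 is quaternary), so hydride shift is excluded.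
- Weak points: C1–H is also 1,5-related to the carbenoid carbon and offers a second five-membered insertion. The C5 methylene is flanked by quaternary C4 and deactivated by the ester on C4. Cyclopropanation of the C16=C17 alkene competes, and two stereocentres must come out right in one event. A5 already contains the lactone and the 12α oxygen, so the problem the chosen plan solves in its key step is simply assumed solved. After A6 the acetonide and two methyl esters, one of them axial at C19, must be removed beside the lactone.
- Comparison: as a ring-forming event this is better founded than the key step of the chosen plan. It is, however, the longest road to reach. The chosen plan sets against it the purchase of ring B's precursor together with C5, and a key step that leaves nothing to deprotect.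

Key step: step 4

Remark: α and β refer to the conventional gibberellin drawing (C19 and C20 on the α face; the target is 2β,3β-dihydroxy with a 20,12α-lactone, as its SMILES encodes). ent-Kaurenoic acid 1 is taken as a purchasable natural product. Each enzymatic step is written as a cell-free incubation with a stoichiometric terminal reductant (D-glucose through glucose dehydrogenase for the P450 steps, 2-oxoglutaric acid for the dioxygenase steps); 2-oxoglutaric acid contributes no atoms to any product and is therefore treated as a reagent.

## Route

Step 1
Reactants: 1 ent-kaurenoic acid (ent-kaur-16-en-19-oic acid)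
Product: 4 ent-gibberell-16-ene-7,19-dioic acid (ring B contracted diacid with the C20 methyl), via 7β-hydroxy acid 2 (not isolated), via C7 aldehyde 3 (not isolated)
Conditions: ent-kaurenoic acid oxidase (P450 of the CYP88A subfamily) plus NADPH–cytochrome P450 reductase as yeast microsomes, NADP+ (cat.), D-glucose, glucose dehydrogenase, air, Tris·HCl pH 7.5, 30 °C; then HCl to pH 3, EtOAc
Reagents that add atoms: dioxygen, O=O
Why: Known three-stage oxidation by the P450 ent-kaurenoic acid oxidase of gibberellin biosynthesis on its own substrate: hydroxylation of C7 on the β face, then hydrogen abstraction at C6 with 1,2-shift of C8 from C7 to C6 (ring B contraction, C7 leaves the ring as the aldehyde), then aldehyde oxidation. The enzyme removes the 6β hydrogen, so the 6α hydrogen stays and C7 ends on the β face of the new stereocentre C6; the six stereocentres of 1 are untouched.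

Step 2
Reactants: 4 ent-gibberell-16-ene-7,19-dioic acid
Product: 7 ent-gibberell-16-ene-7,19,20-trioic acid (triacid), via C20 alcohol 5 (not isolated), via C20 aldehyde 6 (not isolated)
Conditions: recombinant gibberellin 20-oxidase of the Cucurbita maxima seed type, 2-oxoglutaric acid (excess), FeSO4 (cat.), sodium L-ascorbate, catalase, air, Tris·HCl pH 7.5, 30 °C; then HCl to pH 3, EtOAc
Reagents that add atoms: dioxygen, O=O
Why: Known 2-oxoglutarate-dependent non-haem iron dioxygenase chemistry: the 20-oxidase of pumpkin seed oxidises the C20 methyl of this diacid through alcohol and aldehyde and is the member of its family that releases the tricarboxylic acid instead of expelling C20. Each turnover couples decarboxylation of 2-oxoglutarate to an iron-oxo species (ascorbate keeps the resting iron divalent) that hydroxylates C20; no stereocentre is formed or touched.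

Step 3
Reactants: 7 ent-gibberell-16-ene-7,19,20-trioic acid
Product: 9 ent-2α,3α-dihydroxygibberell-16-ene-7,19,20-trioic acid (2β,3β-dihydroxy triacid), via 3β-hydroxy triacid 8 (not isolated)
Conditions: recombinant gibberellin 2β,3β-hydroxylase of Cucurbita maxima endosperm, 2-oxoglutaric acid (excess), FeSO4 (cat.), sodium L-ascorbate, catalase, air, Tris·HCl pH 7.5, 30 °C; then HCl to pH 3, EtOAc
Reagents that add atoms: dioxygen, O=O
Why: Known 2-oxoglutarate-dependent dioxygenase hydroxylation of gibberellins in ring A: the bifunctional 2β,3β-hydroxylase of pumpkin endosperm accepts C20 tricarboxylic acids and hydroxylates C3 and then C2. The iron-oxo species removes the β hydrogen and returns hydroxyl to the same face of the same carbon (retention), so both new stereocentres (3β axial, 2β equatorial) are fixed by the enzyme.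

Step 4
Reactants: 9 ent-2α,3α-dihydroxygibberell-16-ene-7,19,20-trioic acid
Product: 11 target lactone (2β,3β-dihydroxy-ent-gibberell-16-ene-7,19,20-trioic acid 20,12α-lactone), via 12α-hydroxy triacid 10 (not isolated)
Conditions: gibberellin 12α-hydroxylase of the CYP714A subfamily (variant selected on 9) plus NADPH–cytochrome P450 reductase as yeast microsomes, NADP+ (cat.), D-glucose, glucose dehydrogenase, air, KH2PO4/K2HPO4 buffer pH 7.4, 28 °C; then aq. HCl to pH 2.5, EtOAc, 23 °C
Reagents that add atoms: dioxygen, O=O
Why: Proposed new method: P450 12α-hydroxylation is known for C20 gibberellins that still carry the C20 methyl group (diacids of the type of 4, with a recombinant CYP714-family enzyme and with pumpkin microsomes) and P450 hydroxylation of other diterpenoid acids is common, but hydroxylation of a 2,3-dihydroxy tricarboxylic acid with lactone closure in the same operation has not been shown, so the step is argued from mechanism. The ferryl-oxo porphyrin radical cation of the enzyme (formally tetravalent iron) abstracts the axial 12α hydrogen and the C12 radical recombines with the iron-bound hydroxyl on the same face (oxygen rebound), so the C12–O bond forms with retention and the new stereocentre is fixed by the active site, helped by the C15–C16 bridge that covers the β face of ring C. The hydroxy triacid 10 is not isolated: its 12α-hydroxyl and the C9–C10 bond are 1,3-diaxial on the ring C chair, which holds the oxygen against the C20 carboxyl, and at pH 2.5 it closes by 6-exo-trig acyl substitution to the δ-lactone (a 2-oxabicyclo[3.3.1]nonan-3-one built on C9, C11 and C12). The closure is regiospecific because no other hydroxyl can reach a carboxyl in a strain-free ring: the 2β- and 3β-hydroxyls lie on the face opposite C19 and C20, and C7 is remote. The selectivity that must be won is C12α against C13–H, the other ring C hydrogens and the C16=C17 alkene. The substrate contributes an unhindered axial 12α hydrogen on the open α face next to a carboxylate that can serve as a binding handle. The rest is asked of the pocket, to be secured by screening CYP714-family and soluble bacterial gibberellin-binding P450s and by mutagenesis that places a cationic residue opposite C20 and makes room for the ring A diol.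

## Compound list

1 | ent-kaurenoic acid (ent-kaur-16-en-19-oic acid) | C=C1C[C@]23C[C@H]1CC[C@H]2[C@@]2(CCC[C@@](C)(C(=O)O)[C@H]2CC3)C | starting material
2 | ent-7α-hydroxykaur-16-en-19-oic acid (7β-hydroxyl in the conventional drawing; formed in the flask, not isolated) | C=C1C[C@]23C[C@H]1CC[C@H]2[C@@]2(CCC[C@@](C)(C(=O)O)[C@H]2C[C@@H]3O)C | intermediate
3 | ent-7-oxogibberell-16-en-19-oic acid (ring B contracted, CHO on the β face of C6, C19 acid, C20 methyl; not isolated) | C=C1C[C@]23C[C@H]1CC[C@H]2[C@@]2(CCC[C@@](C)(C(=O)O)[C@H]2[C@@H]3C=O)C | intermediate
4 | ent-gibberell-16-ene-7,19-dioic acid (ring B contracted diacid with the C20 methyl) | C=C1C[C@]23C[C@H]1CC[C@H]2[C@@]2(CCC[C@@](C)(C(=O)O)[C@H]2[C@@H]3C(=O)O)C | intermediate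
5 | ent-20-hydroxygibberell-16-ene-7,19-dioic acid (C20 alcohol, open hydroxy acid form; not isolated) | C=C1C[C@]23C[C@H]1CC[C@H]2[C@@]2(CCC[C@@](C)(C(=O)O)[C@H]2[C@@H]3C(=O)O)CO | intermediate
6 | ent-20-oxogibberell-16-ene-7,19-dioic acid (C20 aldehyde; not isolated) | C=C1C[C@]23C[C@H]1CC[C@H]2[C@@]2(CCC[C@@](C)(C(=O)O)[C@H]2[C@@H]3C(=O)O)C=O | intermediate
7 | ent-gibberell-16-ene-7,19,20-trioic acid (triacid) | C=C1C[C@]23C[C@H]1CC[C@H]2[C@@]2(CCC[C@@](C)(C(=O)O)[C@H]2[C@@H]3C(=O)O)C(=O)O | intermediate
8 | ent-3α-hydroxygibberell-16-ene-7,19,20-trioic acid (3β-hydroxy triacid; not isolated) | C=C1C[C@]23C[C@H]1CC[C@H]2[C@@]2(CC[C@H](O)[C@@](C)(C(=O)O)[C@H]2[C@@H]3C(=O)O)C(=O)O | intermediate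
9 | ent-2α,3α-dihydroxygibberell-16-ene-7,19,20-trioic acid (2β,3β-dihydroxy triacid) | C=C1C[C@]23C[C@H]1CC[C@H]2[C@@]2(C[C@H](O)[C@H](O)[C@@](C)(C(=O)O)[C@H]2[C@@H]3C(=O)O)C(=O)O | intermediate
10 | 2β,3β,12α-trihydroxy triacid (12α-hydroxy derivative of 9; not isolated) | C=C1C[C@]23C[C@H]1[C@@H](O)C[C@H]2[C@@]2(C[C@H](O)[C@H](O)[C@@](C)(C(=O)O)[C@H]2[C@@H]3C(=O)O)C(=O)O | intermediate
11 | 2β,3β-dihydroxy-ent-gibberell-16-ene-7,19,20-trioic acid 20,12α-lactone (CNP0212122.1) | C=C1C[C@]23C[C@H]1[C@@H]1C[C@H]2[C@@]2(C[C@H](O)[C@H](O)[C@@](C)(C(=O)O)[C@H]2[C@@H]3C(=O)O)C(=O)O1 | target

## Step count and least certain steps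

Total step count: 4. Longest linear sequence: 4 steps (1 → 4 → 7 → 9 → 11). Step 1 is ranked safest, since it uses the recombinant enzyme on its own substrate.

**Step 4 (key step, proposed new method).** Several things may go wrong:
- no productive binding, because a membrane-bound hydroxylase shaped for a C20-methyl diacid may not admit a triacid diol whose third carboxylate sits next to the carbon to be oxidised;
- loss of site selectivity, through hydroxylation at C13 or epoxidation of the exocyclic alkene, both known outcomes in this enzyme family;
- a second oxidation of the new alcohol to the ketone while it stays open-chain at pH 7.4;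
- slow lactonisation that tempts stronger acid and so isomerisation of the exocyclic alkene.

The fallback uses known chemistry and changes the order of events, so that the lactone oxygen is introduced where 12α-hydroxylation is established and the ring closes after C20 oxidation. It sets out from 4. The 12α-hydroxylase of the CYP714A subfamily, under the conditions of step 1 and acting on the C20-methyl diacid, would give the 12α-hydroxy C20-methyl diacid F1. The 20-oxidase of step 2 would take F1 through the 12α,20-dihydroxy diacid F2 and the 12α-hydroxy C20 aldehyde F3 to the 12α-hydroxy triacid F4, kept at pH 7.5 as the open carboxylate. The 2β,3β-hydroxylase of step 3 would then hydroxylate F4 through the 3β,12α-dihydroxy triacid F5 to 10, where the route is rejoined; acidification as in step 4 closes 10 to 11. This is the order in which 12α-oxygenated gibberellins are processed by the pumpkin endosperm enzymes.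

**Step 3.** The likely failure is arrest after the first hydroxylation through self-inactivation of the dioxygenase, so that mono- and dihydroxy triacids have to be separated; a recombinant fusion protein may also lose the C2 activity of the native enzyme. The fallback replaces the two isolated dioxygenase steps by one native cascade. It sets out from 4, which is incubated with the dialysed soluble enzyme fraction of immature Cucurbita maxima endosperm (2-oxoglutaric acid, FeSO4, sodium L-ascorbate, air, pH 7.5), the tissue whose enzymes carry C20 oxidation and both ring A hydroxylations through to the 2β,3β-dihydroxy triacid. The cascade passes 5, 6, 7 and 8. Where ring A hydroxylation overtakes the last C20 oxidation, the 3β-hydroxy C20 aldehyde F6 takes the place of 7 and is oxidised on to 8. The route is rejoined at 9.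

**Step 2.** The likely failures are loss of C20 as CO2 at the aldehyde stage (diversion into the C19 series), or arrest at the alcohol stage through closure of the 19,20-lactone outside the enzyme. The fallback finishes the oxidation chemically. It sets out from 4: the enzymatic oxidation is stopped at the aldehyde stage by a short incubation with limiting 2-oxoglutaric acid, aldehyde 6 is isolated, and a Pinnick oxidation (NaClO2, NaH2PO4, 2-methylbut-2-ene, t-BuOH/H2O, 23 °C) converts it to 7, where the route is rejoined. The alkene scavenger protects the exocyclic methylene from hypochlorous acid, and the 19,20-lactol of 6 opens under the buffered conditions. This fallback makes no compound outside the compound list (F0).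

## Further compounds

F1 | step 4 | 12α-hydroxy C20-methyl diacid (ent-12β-hydroxygibberell-16-ene-7,19-dioic acid) | C=C1C[C@]23C[C@H]1[C@@H](O)C[C@H]2[C@@]2(CCC[C@@](C)(C(=O)O)[C@H]2[C@@H]3C(=O)O)C
F2 | step 4 | 12α,20-dihydroxy diacid (ent-12β,20-dihydroxygibberell-16-ene-7,19-dioic acid) | C=C1C[C@]23C[C@H]1[C@@H](O)C[C@H]2[C@@]2(CCC[C@@](C)(C(=O)O)[C@H]2[C@@H]3C(=O)O)CO
F3 | step 4 | 12α-hydroxy C20 aldehyde (ent-12β-hydroxy-20-oxogibberell-16-ene-7,19-dioic acid) | C=C1C[C@]23C[C@H]1[C@@H](O)C[C@H]2[C@@]2(CCC[C@@](C)(C(=O)O)[C@H]2[C@@H]3C(=O)O)C=O
F4 | step 4 | 12α-hydroxy triacid (ent-12β-hydroxygibberell-16-ene-7,19,20-trioic acid) | C=C1C[C@]23C[C@H]1[C@@H](O)C[C@H]2[C@@]2(CCC[C@@](C)(C(=O)O)[C@H]2[C@@H]3C(=O)O)C(=O)O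
F5 | step 4 | 3β,12α-dihydroxy triacid (ent-3α,12β-dihydroxygibberell-16-ene-7,19,20-trioic acid) | C=C1C[C@]23C[C@H]1[C@@H](O)C[C@H]2[C@@]2(CC[C@H](O)[C@@](C)(C(=O)O)[C@H]2[C@@H]3C(=O)O)C(=O)O
F6 | step 3 | 3β-hydroxy C20 aldehyde diacid (ent-3α-hydroxy-20-oxogibberell-16-ene-7,19-dioic acid) | C=C1C[C@]23C[C@H]1CC[C@H]2[C@@]2(CC[C@H](O)[C@@](C)(C(=O)O)[C@H]2[C@@H]3C(=O)O)C=O
F0 | step 2 | none | none
A1 | alternative 1 | C12 phenol with a C6 malonate, an aryl group on quaternary C10 and a propargyl group on C8 (ring A acetonide, methyl esters) | C#CCc1ccc(O)cc1[C@@]1(C[C@H](OC(C)(C)O2)[C@H]2[C@@](C)(C(=O)OC)[C@H]1C(C(=O)OC)C(=O)OC)C(=O)OC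
A2 | alternative 1 | ring A/B/C cyclohexa-2,5-dienone with quaternary C8 | C#CC[C@]12C=CC(=O)C=C1[C@@]1(C[C@H](OC(C)(C)O3)[C@H]3[C@@](C)(C(=O)OC)[C@H]1C2(C(=O)OC)C(=O)OC)C(=O)OC
A3 | alternative 2 | 12α Se-phenyl selenocarbonate of the C1=C10 en-2-one (3β-silyl ether, dimethyl ester) | C=C1C[C@]23C[C@H]1[C@@H](OC(=O)[Se]c1ccccc1)C[C@H]2C2=CC(=O)[C@H](O[Si](C)(C)C(C)(C)C)[C@@](C)(C(=O)OC)[C@H]2[C@@H]3C(=O)OC
A4 | alternative 2 | 20,12α-lactone C2 ketone with quaternary C10 (3β-silyl ether, dimethyl ester) | C=C1C[C@]23C[C@H]1[C@@H]1C[C@H]2[C@@]2(CC(=O)[C@H](O[Si](C)(C)C(C)(C)C)[C@@](C)(C(=O)OC)[C@H]2[C@@H]3C(=O)OC)C(=O)O1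
A5 | alternative 3 | C6 α-diazo ester on C8 with ring B open (20,12α-lactone, acetonide, C19 methyl ester) | C=C1C[C@]2(C(=[N+]=[N-])C(=O)OC)C[C@H]1[C@@H]1C[C@H]2[C@@]2(C[C@H](OC(C)(C)O3)[C@H]3[C@@](C)(C(=O)OC)C2)C(=O)O1
A6 | alternative 3 | protected target (2,3-acetonide, C7 and C19 dimethyl ester) | C=C1C[C@]23C[C@H]1[C@@H]1C[C@H]2[C@@]2(C[C@H](OC(C)(C)O4)[C@H]4[C@@](C)(C(=O)OC)[C@H]2[C@@H]3C(=O)OC)C(=O)O1
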